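| setting | maple | oak | flask |
|---|---|---|---|
| left-handed substrate | 0.59 M | 0.59 M | 0.59 M |
| right-handed substrate | 0.59 M | 0.59 M | 0.59 M |
| reagent | 1.47 M | 0.73 M | 1.47 M |
| remark | the very flask that is asked about, followed so far | run made earlier |  |
| time |  |  | 1.5 h |

- maple (time / min: left-handed product / %, left-handed substrate / %): 4.00: 21.5, 31.6; 10.0: 32.3, 21.9; 25.0: 43.9, 17.5; 50.0: 49.8, 11.0
- oak (time / min: left-handed product / %, left-handed substrate / %): 2.00: 6.3, 42.0; 4.00: 12.3, 38.5; 6.00: 14.4, 37.9; 8.00: 20.3, 34.6

(scatter of a reading: 1 percentage point)

- eta: at 1.5 h take out 90 % of the left-handed product then present, then wait 50 min
- zeta: change nothing and wait 50 min more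
- alpha: at 1.5 h add reagent, 50.0 % of the amount charged, then wait 50 min
- epsilon: at 1.5 h add left-handed substrate, 50.0 % of the amount charged, then wait 50 min

- reagent is single-handed; left-handed substrate and right-handed substrate are mirror images of each other, charged as a racemate, each of them at the stated concentration
- what is taken out of left-handed product is counted as made
- additions bring no volume worth counting
- the handed part of reagent does not stay in what it makes, so the products of the two hands are mirror images too

1. left-handed product, in percent of the left-handed substrate and right-handed substrate together first charged, at 1.5 h
2. the remedy with the largest gain of left-handed product, or "none" below 2 percentage points (eta / zeta / alpha / epsilon / none)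
3. left-handed product present, with what was taken out counted in, in percent of the left-handed substrate and right-handed substrate together first charged, after zeta
4. left-handed product present, with what was taken out counted in, in percent of the left-handed substrate and right-handed substrate together first charged, after alpha

The easy step is to count what has gone. In maple at 50.0 min, left-handed product and left-handed substrate add up to 60.8 %, more than the 50.0 % charged as left-handed substrate, so right-handed substrate feeds the left-handed pool, and the two substrates are taken as equal. Then 78.0 % of the substrates has been turned, and the left share, left-handed product per substrate turned, reads 63.8 %. The last oak reading gives 65.9 %.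

Next comes the turn rate in maple, left-handed product made per minute over the left-handed substrate standing. It falls from 0.0393 /min to 0.0166 /min over the last two intervals, a fading constant of 0.0432 /min, which is a half-life of 16.0 min. Summed from the last reading to 1.5 h, that fading rate gives 0.184 turns. With the pool held at its last reading, left-handed product reaches 51.8 %.

Holding the pool is the weak link. By the left share, that product leaves a pool of 9.42 %, so the mean pool gives 51.7 %, the number to commit to. Fresh reagent in alpha, 62.3 % of the substrate charge, exceeds the 18.8 % of substrates left, so with that pool turned at the left share, alpha reckons to 63.7 %.

The forecast gave 54.5 % for now, above this reckoning, with alpha as the best remedy, 56.5 % after zeta and 63 % after alpha, and of the first it said: “Extrapolating gives about 54.5% at 1.5 h”.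

The flask gives 50.7 %, alpha with a gain of 9.5 percentage points, 51.5 % after zeta and 60.2 % after alpha.

    2 reagent → homo dimer (k = 0.0289 /M/min)
    reagent + right-handed substrate → right-handed product (k = 0.0756 /M/min)
    left-handed substrate ⇌ right-handed substrate (k = 0.223 /min)
    reagent + left-handed substrate → left-handed product (k = 0.132 /M/min)

At 90.0 min the flask is close to rest but not there. Free reagent stands at 1.64 % of its charge, or 2.05 % of the substrate charge, and with one reagent per substrate turned, the left share of that is 1.31 %. Left until 900 min, the flask adds 1.3 points of left-handed product, while reagent, the limiting reagent, stands at 0 % and left-handed substrate at 8.25 %.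

In the neighbour flask charged with 0.37 M of reagent, reagent is 31.4 % of the substrate charge, so the left share gives 20.0 %. The computed flask gives 18.1 %, with homo dimer at 0.0160 M.

All runs are calculated for an exercise.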